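The runs were generated by integration for substances that don't exist.

The question is what stands in the flask at 15 d, and before any value is reckoned each given number is tried against the earlier runs for how well it has to be known.

| flask | X | Z | remark | time |
|---|---|---|---|---|
| teal | 0.025 M | 0.34 mM | run made earlier |  |
| blue | 0.025 M | 0.75 mM | run made earlier |  |
| flask | 0.025 M | 0.50 mM |  | 15 d |

- teal (time / d: X / %, Q / %, E / %): 0.833: 4.8, 7.9, 17.1; 2.50: 0.1, 14.6, 19.5; 4.00: 0, 17.1, 19.1; 6.00: 0, 16.6, 19.1; 10.0: 0.4, 16.1, 18.2; 12.0: 0, 16.5, 18.8
- blue (time / d: X / %, Q / %, E / %): 2.08: 0.9, 17.2, 15.5; 4.00: 0, 20.1, 15.1; 6.00: 0.1, 19.7, 15.7; 8.00: 0.4, 19.2, 15.0; 10.0: 0.6, 19.7, 15.7; 12.0: 0.2, 19.5, 14.4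

(readings scatter by 0.5 percentage points)

- at 15 d, what has stopped the reaction, if anything has (all of X has reacted / it is still moving / forward and back rates have come level / no working catalyst is left)
- share of the X used up at 15 d
- Q at 15 d, in percent of the X charged
- E at 15 d, in percent of the X charged
- amount of Q if the flask were left three thousand times as long, in percent of the X charged

- in percentages every species weighs as the X in it: one E counts as two
- the reaction counts as stopped when no species that holds the X changes by six tenths of a point or more over the second half of the time

- The time needs little care, since in the teal run X reads 0% at 4.00 d and Q goes from 17.1% there to 16.5% at 12.0 d, a drift close to the scatter of 0.5 percentage points.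
- Z needs more care: going from the teal to the blue run, the mean plateau of E reads 18.8% and then 15.2%.
- With each plateau replaced by its mean, the single-route share W = Q + 0.5E counts each Q and each E once, and it reads 26.0% in the teal run and 27.2% in the blue run, a shift smaller than that of E.
- For the flask, this reckoning takes the mean of the two, W = 26.6%, which may be off by about 0.63 points.
- The X charge is the same in both runs and so stays untested; this reckoning assumes that the remainder of the charge leaves X in pairs, so that R, the ratio of that remainder to W, here 2.76, scales with the charge.
- Interpolating on log Z gives E = 17.0% for the flask, and W then gives Q = 18.1%.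
- The forecast says all of X has reacted, with conversion 99.9%, Q 18.1%, E 17.1% and a long-time Q of 18.1%, on the ground “I treat it as a stable sink.”
- The flask gives all of X has reacted: conversion 100%, Q 17.8%, E 17.0%, long-time Q 17.8%, and so W = 26.3%.

    X → D (k = 1.50 × 10⁻⁵ /s)
    Z + D → Z + Q (k = 0.0520 /M/s)
    2 X → J (k = 0.00210 /M/s)
    X + D → E (k = 0.00400 /M/s)
    Z → L (k = 5.70 × 10⁻⁸ /s)

- The unseen share is J, and the pair step 2 X → J is the main reason why E stays low: the flask without that step gives E 66.9% against 17.0%.
- For the same flask with 0.062 M of X, R scaled by the charge gives W = 12.8%, and that flask computes to W = 14.9%, a gap of 2.1 points.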